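**Retrosynthetic overview**

- The strategy rests on the benzene-1,3-diol ring, which has hydroxyls on C1 and C3 and its only carbon substituent, the 15-hydroxyheptadecyl chain, on C5. The single stereocentre, chain C15 (S), is separated from the ring by fourteen CH2 groups.
- The arene is cut at C4–C5 and C1–C2. Ring C5, C6 and C1 come from a 2-alkynoate (β-carbon, α-carbon, ester carbon), and ring C2, C3 and C4 come from dimethyl 3-oxopentanedioate. The two ester groups left on C2 and C4 are removed afterwards by hydrolysis and decarboxylation.
- The ynoate comes from a silyl-protected terminal C19 alkynol and methyl chloroformate. The terminal alkyne is reached by zipper isomerisation of the internal alkyne made from (S)-1,2-epoxybutane and 1-pentadecyne.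
- Order of events: the chain is joined first (C4 + C15), the triple bond is moved to the chain end and capped with the ester carbon, and the only ring is formed last in one operation. The stereocentre is bought and never becomes a reaction site.

Key step: step 5

Remark: chain positions are counted from the ring-bound carbon, so the carbinol is chain C15 (S, as in the SMILES); commercial (S)-1,2-epoxybutane of high enantiomeric purity is assumed.

**Route**

Step 1
Reactants: 1 (S)-1,2-epoxybutane [(S)-2-ethyloxirane]; 2 1-pentadecyne
Product: 4 (S)-nonadec-5-yn-3-ol, via lithium pentadec-1-yn-1-ide 3 (not isolated)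
Conditions: 2 (1.3 equiv), n-BuLi, THF, −78 °C; BF3·OEt2, −78 °C; then 1, −78 °C; aq NH4Cl
Reagents that add atoms: none
Why: Yamaguchi–Hirao alkynylation, in which the lithium acetylide opens the BF3-activated epoxide by SN2 attack at the unsubstituted CH2, so no bond to the stereocentre is broken and the S configuration is carried over unchanged.

Step 2
Reactants: 4 (S)-nonadec-5-yn-3-ol
Product: 5 (S)-nonadec-18-yn-3-ol
Conditions: KNH(CH2)3NH2 (from KH, H2N(CH2)3NH2, rt); then 4 (THF co-solvent), 0 °C to rt; ice/H2O quench
Reagents that add atoms: none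
Why: Alkyne zipper isomerisation, in which repeated propargyl/allenyl deprotonation and reprotonation move the triple bond along the chain until it is trapped as the terminal potassium acetylide at the end remote from the oxygen, while the carbinol carbon, held as a non-acidic secondary alkoxide, should keep its configuration.

Step 3
Reactants: 5 (S)-nonadec-18-yn-3-ol
Product: 6 (S)-tert-butyl(nonadec-18-yn-3-yloxy)dimethylsilane
Conditions: TBSCl, imidazole, DMF, rt
Reagents that add atoms: tert-butyldimethylsilyl chloride (TBSCl), CC(C)(C)[Si](C)(C)Cl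
Why: Standard imidazole-promoted silylation of a secondary alcohol, which masks the hydroxyl against the strong bases of the next steps and leaves the terminal alkyne untouched.

Step 4
Reactants: 6 (S)-tert-butyl(nonadec-18-yn-3-yloxy)dimethylsilane; 7 methyl chloroformate
Product: 9 methyl (S)-18-(tert-butyldimethylsilyloxy)icos-2-ynoate, via lithium acetylide 8 (not isolated)
Conditions: n-BuLi, THF, −78 °C; then 7, −78 to 0 °C; aq NH4Cl
Reagents that add atoms: none
Why: Deprotonation of the terminal alkyne and C-acylation of the lithium acetylide by the chloroformate gives the 2-alkynoate, whose new ester carbon later becomes ring C1; the silyl ether is stable to n-BuLi at low temperature.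

Step 5
Reactants: 9 methyl (S)-18-(tert-butyldimethylsilyloxy)icos-2-ynoate; 10 dimethyl 3-oxopentanedioate
Product: 12 dimethyl 2,4-dihydroxy-6-[(15S)-15-(tert-butyldimethylsilyloxy)heptadecyl]benzene-1,3-dicarboxylate, via open-chain Michael adduct 11 (not isolated)
Conditions: 10, NaH, THF, 0 °C to rt; then 9, rt to reflux; any 2-pyranone fraction: NaOMe, MeOH, reflux; 1 M HCl work-up
Reagents that add atoms: none
Why: The sodium enolate of 10 adds through its doubly activated carbon to the β-carbon (C3) of ynoate 9 in a Michael addition (ring bond C5–C4), giving triester 11 as alkene isomers that interconvert through the extended dienolate because the keto ester CH stays acidic. In the isomer with the unsaturated ester cis to the keto ester arm, the second α-carbon of the ketone attacks the former ynoate ester carbonyl and expels methoxide in a Dieckmann acylation (ring bond C2–C1), closing the only ring in a 6-exo-trig mode. The resulting cyclohexadienedione enolises directly to the aromatic 2,4-dihydroxyisophthalate, so no oxidant is needed and both phenols emerge free. This is the known Michael addition–Dieckmann benzannulation of acetonedicarboxylate anions with 2-alkynoates. No stereocentre is formed, and the silyl-protected carbinol, fourteen methylenes from the reacting site, is inert to NaH and NaOMe. The step needs C- over O-acylation in the closure (arene against 2-pyranone) and convergence of the alkene isomers; both should be secured thermodynamically, since under alkoxide the pyranone reopens and the reversible enolate manifold drains into the resorcinolate, while the unbranched chain offers no competing acidic or electrophilic site.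

Step 6
Reactants: 12 dimethyl 2,4-dihydroxy-6-[(15S)-15-(tert-butyldimethylsilyloxy)heptadecyl]benzene-1,3-dicarboxylate
Product: 14 5-[(15S)-15-(tert-butyldimethylsilyloxy)heptadecyl]benzene-1,3-diol, via dicarboxylic acid 13 (not isolated)
Conditions: KOH, MeOH/H2O (degassed), reflux, Ar; cool, 1 M HCl to pH 5 at 0 °C, then 50 °C until CO2 evolution stops
Reagents that add atoms: none
Why: Saponification of both methyl esters followed by protodecarboxylation, which should be easy because each carboxyl is ortho or para to a hydroxyl and so invites ipso-protonation of the electron-rich ring; the secondary silyl ether should tolerate hot alkali and a short exposure to pH 5.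

Step 7
Reactants: 14 5-[(15S)-15-(tert-butyldimethylsilyloxy)heptadecyl]benzene-1,3-diol
Product: 15 Hansfordiol C, 5-[(15S)-15-hydroxyheptadecyl]benzene-1,3-diol
Conditions: HCl (1 M in MeOH), 0 °C to rt
Reagents that add atoms: none
Why: Acid-catalysed methanolysis of the secondary silyl ether (desilylation), to which the resorcinol and the saturated chain are inert and in which the stereocentre is not a reaction site.

**Compound list**

1 | (S)-1,2-epoxybutane | CC[C@H]1CO1 | starting material
2 | 1-pentadecyne | CCCCCCCCCCCCCC#C | starting material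
3 | lithium pentadec-1-yn-1-ide | [Li]C#CCCCCCCCCCCCCC | intermediate (not isolated)
4 | (S)-nonadec-5-yn-3-ol | CC[C@H](O)CC#CCCCCCCCCCCCCC | intermediate
5 | (S)-nonadec-18-yn-3-ol | CC[C@H](O)CCCCCCCCCCCCCCC#C | intermediate
6 | (S)-tert-butyl(nonadec-18-yn-3-yloxy)dimethylsilane | CC[C@H](O[Si](C)(C)C(C)(C)C)CCCCCCCCCCCCCCC#C | intermediate
7 | methyl chloroformate | COC(=O)Cl | starting material
8 | lithium (S)-17-(tert-butyldimethylsilyloxy)nonadec-1-yn-1-ide | CC[C@H](O[Si](C)(C)C(C)(C)C)CCCCCCCCCCCCCCC#C[Li] | intermediate (not isolated)
9 | methyl (S)-18-(tert-butyldimethylsilyloxy)icos-2-ynoate | CC[C@H](O[Si](C)(C)C(C)(C)C)CCCCCCCCCCCCCCC#CC(=O)OC | intermediate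
10 | dimethyl 3-oxopentanedioate | COC(=O)CC(=O)CC(=O)OC | starting material
11 | dimethyl 2-[(18S)-18-(tert-butyldimethylsilyloxy)-1-methoxy-1-oxoicos-2-en-3-yl]-3-oxopentanedioate (alkene isomers, present as its sodium enolate) | CC[C@H](O[Si](C)(C)C(C)(C)C)CCCCCCCCCCCCCCC(=CC(=O)OC)C(C(=O)OC)C(=O)CC(=O)OC | intermediate (not isolated)
12 | dimethyl 2,4-dihydroxy-6-[(15S)-15-(tert-butyldimethylsilyloxy)heptadecyl]benzene-1,3-dicarboxylate | CC[C@H](O[Si](C)(C)C(C)(C)C)CCCCCCCCCCCCCCc1cc(O)c(C(=O)OC)c(O)c1C(=O)OC | intermediate
13 | 2,4-dihydroxy-6-[(15S)-15-(tert-butyldimethylsilyloxy)heptadecyl]benzene-1,3-dicarboxylic acid | CC[C@H](O[Si](C)(C)C(C)(C)C)CCCCCCCCCCCCCCc1cc(O)c(C(=O)O)c(O)c1C(=O)O | intermediate (not isolated)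
14 | 5-[(15S)-15-(tert-butyldimethylsilyloxy)heptadecyl]benzene-1,3-diol | CC[C@H](O[Si](C)(C)C(C)(C)C)CCCCCCCCCCCCCCc1cc(O)cc(O)c1 | intermediate
15 | Hansfordiol C, 5-[(15S)-15-hydroxyheptadecyl]benzene-1,3-diol | CC[C@H](O)CCCCCCCCCCCCCCc1cc(O)cc(O)c1 | target

**Totals and risks**

Total step count: 7. Longest linear sequence: 7 steps (from 1 or 2 to 15).

Steps most likely to fail:

1. Step 5 (ring construction). The Michael adduct may close through the enol oxygen to a 2-pyranone instead of through carbon, may stall at the open-chain stage, or the ynoate may oligomerise under alkoxide. The fallback attaches a preformed, benzyl-protected resorcinol by cross-coupling. It sets out from 1: the lithium acetylide of 1-tridecyne F1 (n-BuLi, BF3·OEt2, THF, −78 °C) should open the epoxide to (S)-heptadec-5-yn-3-ol F2, and the same KNH(CH2)3NH2 isomerisation should convert this into (S)-heptadec-16-yn-3-ol F3. Sonogashira coupling with 1,3-bis(benzyloxy)-5-bromobenzene F4 (PdCl2(PPh3)2, CuI, Et3N, 70 °C) should give (S)-17-[3,5-bis(benzyloxy)phenyl]heptadec-16-yn-3-ol F5. Hydrogenation over Pd/C in EtOAc/MeOH should then saturate the triple bond and remove both benzyl groups in one operation, coming back to the route at 15.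

2. Step 2 (zipper). Migration over thirteen positions may be incomplete and leave internal alkyne and allene isomers, made worse by poor solubility of the long-chain alkoxide in the diamine; the enantiomeric purity of 5 should be confirmed as its Mosher ester. The fallback installs the terminal alkyne by alkylation, with no isomerisation. It sets out from 1: LiC≡CH·H2N(CH2)2NH2 in DMSO should give (S)-hex-5-yn-3-ol F6, and silylation (TBSCl, imidazole, DMF) should give (S)-tert-butyl(hex-5-yn-3-yloxy)dimethylsilane F7. Its lithium acetylide (n-BuLi, THF/DMPU) is alkylated with an excess of 1,11-dibromoundecane F8 to give (S)-[(17-bromoheptadec-5-yn-3-yl)oxy](tert-butyl)dimethylsilane F9. Hydrogenation (H2, Pt/C, EtOAc) should give (S)-[(17-bromoheptadecan-3-yl)oxy](tert-butyl)dimethylsilane F10, and displacement of bromide with LiC≡CH·H2N(CH2)2NH2 in DMSO comes back to the route at 6.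

3. Step 6 (ester removal). Hydrolysis of the two hindered, phenoxide-deactivated esters may be incomplete or stop at a monoacid, and the silyl ether may be slowly lost on prolonged heating in alkali. The fallback carries acid-labile esters so that no hydrolysis is needed. It sets out from 9: the benzannulation of step 5 is run with di-tert-butyl 3-oxopentanedioate F11 (NaH, THF, reflux) to give di-tert-butyl 2,4-dihydroxy-6-[(15S)-15-(tert-butyldimethylsilyloxy)heptadecyl]benzene-1,3-dicarboxylate F12. CF3CO2H in CH2Cl2 followed by warming in aqueous dioxane should remove both tert-butyl groups as 2-methylpropene, release both carboxyls as CO2 and cleave the silyl ether, coming back to the route at 15. Any trifluoroacetate of the secondary alcohol would be removed by K2CO3 in MeOH.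

**Further compounds**

F1 | step 5 | 1-tridecyne | CCCCCCCCCCCC#C
F2 | step 5 | (S)-heptadec-5-yn-3-ol | CC[C@H](O)CC#CCCCCCCCCCCC
F3 | step 5 | (S)-heptadec-16-yn-3-ol | CC[C@H](O)CCCCCCCCCCCCC#C
F4 | step 5 | 1,3-bis(benzyloxy)-5-bromobenzene | Brc1cc(OCc2ccccc2)cc(OCc2ccccc2)c1
F5 | step 5 | (S)-17-[3,5-bis(benzyloxy)phenyl]heptadec-16-yn-3-ol | CC[C@H](O)CCCCCCCCCCCCC#Cc1cc(OCc2ccccc2)cc(OCc2ccccc2)c1
F6 | step 2 | (S)-hex-5-yn-3-ol | CC[C@H](O)CC#C
F7 | step 2 | (S)-tert-butyl(hex-5-yn-3-yloxy)dimethylsilane | CC[C@H](O[Si](C)(C)C(C)(C)C)CC#C
F8 | step 2 | 1,11-dibromoundecane | BrCCCCCCCCCCCBr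
F9 | step 2 | (S)-[(17-bromoheptadec-5-yn-3-yl)oxy](tert-butyl)dimethylsilane | CC[C@H](O[Si](C)(C)C(C)(C)C)CC#CCCCCCCCCCCCBr
F10 | step 2 | (S)-[(17-bromoheptadecan-3-yl)oxy](tert-butyl)dimethylsilane | CC[C@H](O[Si](C)(C)C(C)(C)C)CCCCCCCCCCCCCCBr
F11 | step 6 | di-tert-butyl 3-oxopentanedioate | CC(C)(C)OC(=O)CC(=O)CC(=O)OC(C)(C)C
F12 | step 6 | di-tert-butyl 2,4-dihydroxy-6-[(15S)-15-(tert-butyldimethylsilyloxy)heptadecyl]benzene-1,3-dicarboxylate | CC[C@H](O[Si](C)(C)C(C)(C)C)CCCCCCCCCCCCCCc1cc(O)c(C(=O)OC(C)(C)C)c(O)c1C(=O)OC(C)(C)C
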